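Ring A is built, not decorated. The design exploits the 1,3,5-placement of oxygen on C5, C7 and C8a, with the C8 prenyl group flanked by the C7 and C8a oxygens. This is the substitution pattern produced when a 3-alkoxycyclobutenone is annulated with a 1-siloxyalkyne. One thermal operation forms C8–C8a, C6–C7 and C4a–C8a and releases a phenol whose only unprotected oxygen is the future O1. This settles which ring A carbon carries the prenyl group. The precursors are a four-membered vinylogous 4-methoxybenzyl ester and an open-chain, prenyl-substituted triisopropylsilyl ynol ether. Magnesium-directed ortho-formylation then marks C4a, and the pyranone follows by established 2-sulfinylchromone displacement.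

Key step: step 3

Assumption: the target has no stereocentre and no E/Z-isomeric double bond, so transient stereocentres are carried as racemates; ring positions are given in chromone numbering (O1, C2 to C8a).

Step 1
Reactants: 1 3-ethoxycyclobut-2-en-1-one; 2 4-methoxybenzyl alcohol
Product: 3 3-[(4-methoxybenzyl)oxy]cyclobut-2-en-1-one
Conditions: 2 (2 equiv), camphorsulfonic acid (5 mol %), 5 Å molecular sieves, toluene, rt
Reagents that add atoms: none
Why: Acid-catalysed vinylogous transesterification (addition–elimination at C3 of the protonated enone) is an equilibrium that the sieves shift by binding ethanol, and room temperature lies far below the onset of electrocyclic ring opening, so no ketene is lost to the alcohol.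

Step 2
Reactants: 4 ethyl 4-methylpent-3-enoate
Product: 7 triisopropyl[(5-methylhex-4-en-1-yn-1-yl)oxy]silane, via lithium dibromoenolate 5 (not isolated), via lithium ynolate 6 (not isolated)
Conditions: CH2Br2, lithium 2,2,6,6-tetramethylpiperidide, THF, −78 °C, then 4; LiN(SiMe3)2; n-BuLi, −78 °C to rt; TIPSOTf, −78 to 0 °C
Reagents that add atoms: dibromomethane BrCBr; triisopropylsilyl triflate CC(C)[Si](C(C)C)(C(C)C)OS(=O)(=O)C(F)(F)F
Why: Kowalski ester homologation stopped at the ynolate stage: the preformed carbenoid LiCHBr2 adds to the ester, LiN(SiMe3)2 converts the released dibromoketone into enolate 5, bromine–lithium exchange triggers the 1,2-shift of the prenyl group to give ynolate 6, and the bulky silyl triflate traps it on oxygen, not on carbon.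

Step 3
Reactants: 3 3-[(4-methoxybenzyl)oxy]cyclobut-2-en-1-one; 7 triisopropyl[(5-methylhex-4-en-1-yn-1-yl)oxy]silane
Product: 12 5-[(4-methoxybenzyl)oxy]-2-(3-methylbut-2-en-1-yl)-3-[(triisopropylsilyl)oxy]phenol, via vinylketene 8 (not isolated), via 4-vinylcyclobutenone 9 (not isolated), via dienylketene 10 (not isolated), via cyclohexadienone 11 (not isolated)
Conditions: 7 (1.3 equiv), toluene, 110 °C, slow addition of 3, then 120 °C (sealed tube)
Reagents that add atoms: none
Why: Danheiser benzannulation in its siloxyalkyne form: conrotatory four-electron opening of 3 gives vinylketene 8, whose ketene C=C adds (2+2) to the electron-rich triple bond of 7 to give 4-vinylcyclobutenone 9 (C8–C8a and C6–C7 bonds). A second four-electron opening leads to dienylketene 10, and ring A closes by disrotatory six-electron electrocyclisation (C4a–C8a bond) to cyclohexadienone 11, which tautomerises to phenol 12. The only selectivity required is the orientation of the (2+2) step; oxygen donation makes the prenyl-substituted alkyne carbon the nucleophilic terminus and it bonds to the electrophilic central carbon of the ketene, so O1 emerges unprotected at C8a next to C8 while O7 carries silicon and O5 the 4-methoxybenzyl group. A direct (4+2) union of 8 and 7 with the same polarity would give the same phenol, since C2 and C4 of the cyclobutenone both finish as ring CH. The closest known reaction is the annulation of 3-alkylcyclobutenones with triisopropylsiloxyalkynes to resorcinol monosilyl ethers; intermediates of type 9 in every such reaction show that a 3-oxygenated cyclobutenone opens at these temperatures, and slow addition of 3 to excess 7 keeps 8 from acylating 12. No stereocentre is created in 12; the one in 9 is racemic and vanishes on ring opening.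

Step 4
Reactants: 12 5-[(4-methoxybenzyl)oxy]-2-(3-methylbut-2-en-1-yl)-3-[(triisopropylsilyl)oxy]phenol
Product: 14 2-hydroxy-6-[(4-methoxybenzyl)oxy]-3-(3-methylbut-2-en-1-yl)-4-[(triisopropylsilyl)oxy]benzaldehyde, via salicyl alcohol magnesium salt 13 (not isolated)
Conditions: MgCl2 (2 equiv), Et3N (4 equiv), (CH2O)n (6 equiv), THF, reflux; cold aqueous citric acid work-up
Reagents that add atoms: paraformaldehyde (as formaldehyde) C=O
Why: Casnati–Skattebøl ortho-formylation: the magnesium phenoxide delivers coordinated formaldehyde only ortho to the free hydroxyl, which can only be the future C4a because the other ortho carbon bears the prenyl group, and alkoxide 13 then passes hydride to a second formaldehyde, all without an electrophilic halogen that could trigger haloetherification of the o-prenylphenol.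

Step 5
Reactants: 14 2-hydroxy-6-[(4-methoxybenzyl)oxy]-3-(3-methylbut-2-en-1-yl)-4-[(triisopropylsilyl)oxy]benzaldehyde
Product: 15 2-(1-hydroxyethyl)-3-[(4-methoxybenzyl)oxy]-6-(3-methylbut-2-en-1-yl)-5-[(triisopropylsilyl)oxy]phenol (racemic)
Conditions: MeMgBr (2.5 equiv), THF, −78 to 0 °C; pH 7 buffer work-up
Reagents that add atoms: methylmagnesium bromide C[Mg]Br
Why: Grignard addition to a salicylaldehyde, in which the first equivalent forms the phenoxide and the second adds to the chelated aldehyde; the carbinol centre forms as a racemate without consequence because step 6 erases it.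

Step 6
Reactants: 15 2-(1-hydroxyethyl)-3-[(4-methoxybenzyl)oxy]-6-(3-methylbut-2-en-1-yl)-5-[(triisopropylsilyl)oxy]phenol
Product: 16 1-{2-hydroxy-6-[(4-methoxybenzyl)oxy]-3-(3-methylbut-2-en-1-yl)-4-[(triisopropylsilyl)oxy]phenyl}ethan-1-one
Conditions: MnO2 (15 equiv), CH2Cl2, rt
Reagents that add atoms: none
Why: Neutral MnO2 oxidation of an electron-rich benzylic alcohol gives the hydrogen-bonded o-hydroxyacetophenone and leaves the isolated trisubstituted alkene, the benzyl-type ether and the silyl ether untouched.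

Step 7
Reactants: 16 1-{2-hydroxy-6-[(4-methoxybenzyl)oxy]-3-(3-methylbut-2-en-1-yl)-4-[(triisopropylsilyl)oxy]phenyl}ethan-1-one
Product: 18 5-[(4-methoxybenzyl)oxy]-2-(methylsulfanyl)-8-(3-methylbut-2-en-1-yl)-7-[(triisopropylsilyl)oxy]-4H-chromen-4-one, via ketene dithioacetal phenoxide 17 (not isolated)
Conditions: LiN(SiMe3)2 (3.2 equiv), THF, −78 °C; CS2, −78 to 0 °C; MeI (2.05 equiv), 0 °C; then 55 °C
Reagents that add atoms: carbon disulfide S=C=S; iodomethane CI
Why: Ketene dithioacetal formation from a methyl ketone enolate (CS2, then double S-methylation) is followed by intramolecular conjugate addition–elimination of the phenoxide with loss of methanethiolate, the classical entry to 2-(methylsulfanyl)chromones, and only O1 is free to close, so only the 8-prenyl isomer can form.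

Step 8
Reactants: 18 5-[(4-methoxybenzyl)oxy]-2-(methylsulfanyl)-8-(3-methylbut-2-en-1-yl)-7-[(triisopropylsilyl)oxy]-4H-chromen-4-one
Product: 19 5-[(4-methoxybenzyl)oxy]-2-(methylsulfinyl)-8-(3-methylbut-2-en-1-yl)-7-[(triisopropylsilyl)oxy]-4H-chromen-4-one (racemic at sulfur)
Conditions: mCPBA (1.0 equiv), CH2Cl2, −78 to −20 °C
Reagents that add atoms: 3-chloroperbenzoic acid OOC(=O)c1cccc(Cl)c1
Why: Peracid oxidation of a sulfide to the sulfoxide is much faster than epoxidation of a trisubstituted alkene, so one equivalent at low temperature should stop at sulfur; the sulfur stereocentre is racemic and leaves with the sulfinyl group in step 9.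

Step 9
Reactants: 19 5-[(4-methoxybenzyl)oxy]-2-(methylsulfinyl)-8-(3-methylbut-2-en-1-yl)-7-[(triisopropylsilyl)oxy]-4H-chromen-4-one; 20 4-methoxyphenol
Product: 22 5-[(4-methoxybenzyl)oxy]-2-(4-methoxyphenoxy)-8-(3-methylbut-2-en-1-yl)-7-[(triisopropylsilyl)oxy]-4H-chromen-4-one, via sodium 4-methoxyphenoxide 21 (not isolated)
Conditions: 20 (1.05 equiv), NaH (1.05 equiv), THF, 0 °C; then 19, 0 °C
Reagents that add atoms: none
Why: Addition–elimination at C2 of a 2-sulfinylchromone by an aryloxide is the established route to 2-aryloxychromones, and a preformed phenoxide in near-stoichiometric amount at 0 °C spares the hindered aryl silyl ether.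

Step 10
Reactants: 22 5-[(4-methoxybenzyl)oxy]-2-(4-methoxyphenoxy)-8-(3-methylbut-2-en-1-yl)-7-[(triisopropylsilyl)oxy]-4H-chromen-4-one
Product: 23 5-hydroxy-2-(4-methoxyphenoxy)-8-(3-methylbut-2-en-1-yl)-7-[(triisopropylsilyl)oxy]-4H-chromen-4-one
Conditions: MgBr2·OEt2 (3 equiv), Me2S (10 equiv), CH2Cl2, 0 °C to rt
Reagents that add atoms: none
Why: Chelation-assisted ether cleavage: magnesium bound between the C4 carbonyl and O5 activates only the peri benzyl-type ether, dimethyl sulfide captures the 4-methoxybenzyl group, no Brønsted acid or oxidant touches the prenyl group, and the silyl group still on O7 blocks chroman formation.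

Step 11
Reactants: 23 5-hydroxy-2-(4-methoxyphenoxy)-8-(3-methylbut-2-en-1-yl)-7-[(triisopropylsilyl)oxy]-4H-chromen-4-one
Product: 24 5,7-dihydroxy-2-(4-methoxyphenoxy)-8-(3-methylbut-2-en-1-yl)-4H-chromen-4-one (CNP0274214.0)
Conditions: Bu4NF (1.2 equiv), AcOH (1.2 equiv), THF, 0 °C
Reagents that add atoms: none
Why: Fluoride desilylation of an aryl silyl ether para to the chromone carbonyl is fast at 0 °C, and the acetic acid buffer keeps the medium from turning basic enough to attack C2 or to open and reclose the pyranone.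

Compound list
1 | 3-ethoxycyclobut-2-en-1-one | CCOC1=CC(=O)C1 | starting material
2 | 4-methoxybenzyl alcohol | COc1ccc(CO)cc1 | starting material
3 | 3-[(4-methoxybenzyl)oxy]cyclobut-2-en-1-one | O=C1C=C(OCc2ccc(OC)cc2)C1 | intermediate
4 | ethyl 4-methylpent-3-enoate | CCOC(=O)CC=C(C)C | starting material
5 | lithium 1,1-dibromo-5-methylhexa-1,4-dien-2-olate | [Li+].[O-]C(CC=C(C)C)=C(Br)Br | intermediate
6 | lithium 5-methylhex-4-en-1-yn-1-olate | [Li+].[O-]C#CCC=C(C)C | intermediate
7 | triisopropyl[(5-methylhex-4-en-1-yn-1-yl)oxy]silane | CC(C)=CCC#CO[Si](C(C)C)(C(C)C)C(C)C | intermediate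
8 | 3-[(4-methoxybenzyl)oxy]buta-1,3-dien-1-one | O=C=CC(=C)OCc1ccc(OC)cc1 | intermediate
9 | 4-{1-[(4-methoxybenzyl)oxy]ethenyl}-2-(3-methylbut-2-en-1-yl)-3-[(triisopropylsilyl)oxy]cyclobut-2-en-1-one (racemic) | O=C1C(CC=C(C)C)=C(O[Si](C(C)C)(C(C)C)C(C)C)C1C(=C)OCc1ccc(OC)cc1 | intermediate
10 | 5-[(4-methoxybenzyl)oxy]-2-(3-methylbut-2-en-1-yl)-3-[(triisopropylsilyl)oxy]hexa-1,3,5-trien-1-one (ketene and alkoxyvinyl groups cis on C3=C4) | O=C=C(CC=C(C)C)/C(O[Si](C(C)C)(C(C)C)C(C)C)=C\C(=C)OCc1ccc(OC)cc1 | intermediate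
11 | 5-[(4-methoxybenzyl)oxy]-2-(3-methylbut-2-en-1-yl)-3-[(triisopropylsilyl)oxy]cyclohexa-2,4-dien-1-one | O=C1CC(OCc2ccc(OC)cc2)=CC(O[Si](C(C)C)(C(C)C)C(C)C)=C1CC=C(C)C | intermediate
12 | 5-[(4-methoxybenzyl)oxy]-2-(3-methylbut-2-en-1-yl)-3-[(triisopropylsilyl)oxy]phenol | Oc1cc(OCc2ccc(OC)cc2)cc(O[Si](C(C)C)(C(C)C)C(C)C)c1CC=C(C)C | intermediate
13 | 2-(hydroxymethyl)-3-[(4-methoxybenzyl)oxy]-6-(3-methylbut-2-en-1-yl)-5-[(triisopropylsilyl)oxy]phenol (present as its magnesium salt) | OCc1c(O)c(CC=C(C)C)c(O[Si](C(C)C)(C(C)C)C(C)C)cc1OCc1ccc(OC)cc1 | intermediate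
14 | 2-hydroxy-6-[(4-methoxybenzyl)oxy]-3-(3-methylbut-2-en-1-yl)-4-[(triisopropylsilyl)oxy]benzaldehyde | O=Cc1c(O)c(CC=C(C)C)c(O[Si](C(C)C)(C(C)C)C(C)C)cc1OCc1ccc(OC)cc1 | intermediate
15 | 2-(1-hydroxyethyl)-3-[(4-methoxybenzyl)oxy]-6-(3-methylbut-2-en-1-yl)-5-[(triisopropylsilyl)oxy]phenol (racemic) | CC(O)c1c(O)c(CC=C(C)C)c(O[Si](C(C)C)(C(C)C)C(C)C)cc1OCc1ccc(OC)cc1 | intermediate
16 | 1-{2-hydroxy-6-[(4-methoxybenzyl)oxy]-3-(3-methylbut-2-en-1-yl)-4-[(triisopropylsilyl)oxy]phenyl}ethan-1-one | CC(=O)c1c(O)c(CC=C(C)C)c(O[Si](C(C)C)(C(C)C)C(C)C)cc1OCc1ccc(OC)cc1 | intermediate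
17 | lithium 2-[3,3-bis(methylsulfanyl)prop-2-enoyl]-3-[(4-methoxybenzyl)oxy]-6-(3-methylbut-2-en-1-yl)-5-[(triisopropylsilyl)oxy]phenolate | [Li+].[O-]c1c(CC=C(C)C)c(O[Si](C(C)C)(C(C)C)C(C)C)cc(OCc2ccc(OC)cc2)c1C(=O)C=C(SC)SC | intermediate
18 | 5-[(4-methoxybenzyl)oxy]-2-(methylsulfanyl)-8-(3-methylbut-2-en-1-yl)-7-[(triisopropylsilyl)oxy]-4H-chromen-4-one | CSc1cc(=O)c2c(OCc3ccc(OC)cc3)cc(O[Si](C(C)C)(C(C)C)C(C)C)c(CC=C(C)C)c2o1 | intermediate
19 | 5-[(4-methoxybenzyl)oxy]-2-(methylsulfinyl)-8-(3-methylbut-2-en-1-yl)-7-[(triisopropylsilyl)oxy]-4H-chromen-4-one (racemic at sulfur) | CS(=O)c1cc(=O)c2c(OCc3ccc(OC)cc3)cc(O[Si](C(C)C)(C(C)C)C(C)C)c(CC=C(C)C)c2o1 | intermediate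
20 | 4-methoxyphenol | COc1ccc(O)cc1 | starting material
21 | sodium 4-methoxyphenoxide | COc1ccc([O-])cc1.[Na+] | intermediate
22 | 5-[(4-methoxybenzyl)oxy]-2-(4-methoxyphenoxy)-8-(3-methylbut-2-en-1-yl)-7-[(triisopropylsilyl)oxy]-4H-chromen-4-one | COc1ccc(Oc2cc(=O)c3c(OCc4ccc(OC)cc4)cc(O[Si](C(C)C)(C(C)C)C(C)C)c(CC=C(C)C)c3o2)cc1 | intermediate
23 | 5-hydroxy-2-(4-methoxyphenoxy)-8-(3-methylbut-2-en-1-yl)-7-[(triisopropylsilyl)oxy]-4H-chromen-4-one | COc1ccc(Oc2cc(=O)c3c(O)cc(O[Si](C(C)C)(C(C)C)C(C)C)c(CC=C(C)C)c3o2)cc1 | intermediate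
24 | 5,7-dihydroxy-2-(4-methoxyphenoxy)-8-(3-methylbut-2-en-1-yl)-4H-chromen-4-one (CNP0274214.0) | COc1ccc(Oc2cc(=O)c3c(O)cc(O)c(CC=C(C)C)c3o2)cc1 | target

Total step count: 11. Longest linear sequence: 10 steps (step 1 or step 2, then steps 3 to 11).

Steps most likely to fail

Step 3.
- **Risk:** The donor-stabilised four-membered ring may open too slowly. Ketene dimerisation, acylation of the product phenol by the ketene and thermal decay of the ynol ether could then overtake the annulation.
- **Fallback:** Ring A is taken from the aromatic pool. The fallback sets out from 4-methoxybenzyl alcohol 2 and purchased 2,4,6-trihydroxyacetophenone. C-prenylation of the latter (prenyl bromide, aqueous KOH, 0 °C to rt) should give 1-[2,4,6-trihydroxy-3-(3-methylbut-2-en-1-yl)phenyl]ethan-1-one F1. One equivalent of TIPSCl with imidazole silylates the hydroxyl para to the acetyl group, the only one that cannot hydrogen-bond to it, to give 1-{2,6-dihydroxy-3-(3-methylbut-2-en-1-yl)-4-[(triisopropylsilyl)oxy]phenyl}ethan-1-one F2. Mitsunobu etherification with 2 (PPh3, DIAD, THF) at the less hindered of the two remaining hydroxyls comes back to the route at acetophenone 16 and replaces steps 1 to 6.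

Step 2.
- **Risk:** Deprotonation of the doubly activated CH2 of the β,γ-unsaturated ester could compete with carbenoid addition. The double bond could drift into conjugation, and the ynolate could be partly silylated on carbon.
- **Fallback:** The ynolate is reached by oxidising an acetylide instead of by rearrangement. The fallback sets out from ester 4. Reduction with i-Bu2AlH (toluene, −78 °C) gives 4-methylpent-3-enal F3. Corey–Fuchs olefination (CBr4, PPh3, CH2Cl2, 0 °C) gives 1,1-dibromo-5-methylhexa-1,4-diene F4. n-BuLi (2.1 equiv, THF, −78 °C) gives lithium 5-methylhex-4-en-1-yn-1-ide F5. This is oxidised in the same flask with lithium tert-butyl peroxide (from t-BuOOH and LiN(SiMe3)2, −78 to 0 °C). The fallback comes back to the route at ynolate 6, which TIPSOTf converts to 7 as before.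

Step 8.
- **Risk:** Chemoselectivity may be lost. The sulfur of a vinylogous thioester is a weaker nucleophile than that of a simple sulfide, so epoxidation of the prenyl double bond or over-oxidation could compete.
- **Fallback:** The sulfur chemistry is dropped, and C2 and C3 enter already carrying the aryloxy group. The fallback sets out from aldehyde 14 and 4-methoxyphenol 20. Treating 20 with KH and trichloroethylene (THF) gives 1-{[(E)-1,2-dichloroethenyl]oxy}-4-methoxybenzene F6. n-BuLi (2.2 equiv, −78 °C) converts this to lithium (4-methoxyphenoxy)ethynide F7. Addition of F7 to the lithium phenoxide of 14, followed by a neutral work-up, gives 2-[1-hydroxy-3-(4-methoxyphenoxy)prop-2-yn-1-yl]-3-[(4-methoxybenzyl)oxy]-6-(3-methylbut-2-en-1-yl)-5-[(triisopropylsilyl)oxy]phenol F8 (racemic). MnO2 oxidation gives 1-{2-hydroxy-6-[(4-methoxybenzyl)oxy]-3-(3-methylbut-2-en-1-yl)-4-[(triisopropylsilyl)oxy]phenyl}-3-(4-methoxyphenoxy)prop-2-yn-1-one F9. Its free phenol closes by 6-endo-dig conjugate addition (catalytic K2CO3, acetone). The fallback comes back to the route at 22 and replaces steps 5 to 9.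

Further compounds
F1 | step 3 | 1-[2,4,6-trihydroxy-3-(3-methylbut-2-en-1-yl)phenyl]ethan-1-one | CC(=O)c1c(O)cc(O)c(CC=C(C)C)c1O
F2 | step 3 | 1-{2,6-dihydroxy-3-(3-methylbut-2-en-1-yl)-4-[(triisopropylsilyl)oxy]phenyl}ethan-1-one | CC(=O)c1c(O)cc(O[Si](C(C)C)(C(C)C)C(C)C)c(CC=C(C)C)c1O
F3 | step 2 | 4-methylpent-3-enal | CC(C)=CCC=O
F4 | step 2 | 1,1-dibromo-5-methylhexa-1,4-diene | CC(C)=CCC=C(Br)Br
F5 | step 2 | lithium 5-methylhex-4-en-1-yn-1-ide | [Li]C#CCC=C(C)C
F6 | step 8 | 1-{[(E)-1,2-dichloroethenyl]oxy}-4-methoxybenzene | COc1ccc(O/C(Cl)=C\Cl)cc1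
F7 | step 8 | lithium (4-methoxyphenoxy)ethynide | [Li]C#COc1ccc(OC)cc1
F8 | step 8 | 2-[1-hydroxy-3-(4-methoxyphenoxy)prop-2-yn-1-yl]-3-[(4-methoxybenzyl)oxy]-6-(3-methylbut-2-en-1-yl)-5-[(triisopropylsilyl)oxy]phenol (racemic) | COc1ccc(OC#CC(O)c2c(O)c(CC=C(C)C)c(O[Si](C(C)C)(C(C)C)C(C)C)cc2OCc2ccc(OC)cc2)cc1
F9 | step 8 | 1-{2-hydroxy-6-[(4-methoxybenzyl)oxy]-3-(3-methylbut-2-en-1-yl)-4-[(triisopropylsilyl)oxy]phenyl}-3-(4-methoxyphenoxy)prop-2-yn-1-one | COc1ccc(OC#CC(=O)c2c(O)c(CC=C(C)C)c(O[Si](C(C)C)(C(C)C)C(C)C)cc2OCc2ccc(OC)cc2)cc1
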